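**Plan**

- Labels: rings A/B = naphthalene (A carries the ether oxygen), ring C = carbocycle closed last, ring D = resorcinol ring inside the macrocycle, ring E = 2,6-dihydroxyphenyl; chain C-1' (macrocycle C=O) to C-6', with C-3' (S), C-4' (R), C-5' (R).
- Retrosynthetic cuts: (i) the C=C between the ring E carbinyl carbon and ring B (ring C, cyclodehydration); (ii) in the ten-membered ring the C-1'–C-2(ring D) bond, traced back to a twelve-membered aryl ester on the neighbouring ring D oxygen, and the O–C-1(ring D) ether bond; (iii) C-3'–C-4' (Michael); (iv) C(=O)–ring E (aryllithium); (v) ring A–C-5' (Friedel–Crafts).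
- Enabling feature: in ring D the macrocycle ketone sits at C-2 between the ether oxygen (C-1) and a free OH (C-3). That OH can carry the acyl group as an ester (ring larger by O and C-3 of ring D), and a carbanion at C-2 takes the acyl back (1,3 O→C shift). A 3-acyloxybenzyne gives exactly this carbanion when the ring A naphtholate adds to it.
- Forward order: naphthalene A/B (arylacetoacetate cyclisation) → temporary δ-lactone on ring A → ring E ketone by aryllithium opening → Michael addition → aryl ester with the aryne precursor → twelve-membered ring and its contraction to ten in one operation → demethylation and ring C.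
- Stereochemistry: C-5' from iminium catalysis with an (S)-diarylprolinol silyl ether; C-4' from 1,3-allylic strain in the Z-enolate; C-3' from the anti topicity of the Z-enolate/(E)-enoate Michael addition.

Key step: step 14

Assumption: the target is taken as the tautomer drawn (para-quinone methide of ring B); its prototropic tautomers are the same substance.

**Route**

Step 1
Reactants: 1 3,5-dimethoxyphenylacetic acid; 2 ethyl potassium malonate
Product: 4 ethyl 4-(3,5-dimethoxyphenyl)-3-oxobutanoate, via acyl imidazolide 3 (not isolated)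
Conditions: 1,1′-carbonyldiimidazole, THF, 23 °C; then 2, MgCl2, Et3N, MeCN, 23 → 40 °C; 1 M HCl
Reagents that add atoms: none
Why: Masamune–Brooks C-acylation of the magnesium malonate half-ester by the acyl imidazolide, then decarboxylation, should give the β-keto ester (crossed Claisen-type condensation); no stereocentre.

Step 2
Reactants: 4 ethyl 4-(3,5-dimethoxyphenyl)-3-oxobutanoate
Product: 5 6,8-dimethoxynaphthalene-1,3-diol
Conditions: conc. H2SO4, 0 → 10 °C; ice
Reagents that add atoms: none
Why: Intramolecular Friedel–Crafts acylation by the ester carbonyl at the ring position ortho to the side chain and para to a methoxy group, then enolisation, should give the naphthalene-1,3-diol (classical arylacetoacetate route to naphthoresorcinols).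

Step 3
Reactants: 5 6,8-dimethoxynaphthalene-1,3-diol
Product: 6 6,8-dimethoxy-3-[(triisopropylsilyl)oxy]naphthalen-1-ol
Conditions: TIPSCl (1.05 equiv), imidazole, DMF, 0 °C
Reagents that add atoms: chlorotri(propan-2-yl)silane (TIPSCl), CC(C)[Si](Cl)(C(C)C)C(C)C
Why: Selective O-silylation of the unhindered 3-OH; the 1-OH is peri to the 8-methoxy group, hydrogen-bonded to it and shielded from a bulky silyl chloride.

Step 4
Reactants: 6 6,8-dimethoxy-3-[(triisopropylsilyl)oxy]naphthalen-1-ol
Product: 7 triisopropyl[(4,5,7-trimethoxynaphthalen-2-yl)oxy]silane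
Conditions: NaH, MeI, THF/DMF, 0 → 23 °C
Reagents that add atoms: iodomethane, CI
Why: Williamson O-methylation of the remaining peri phenol as its sodium salt; the aryl triisopropylsilyl ether is stable to these conditions.

Step 5
Reactants: 7 triisopropyl[(4,5,7-trimethoxynaphthalen-2-yl)oxy]silane
Product: 8 4,5,7-trimethoxynaphthalen-2-ol
Conditions: Bu4NF, THF, 0 °C; AcOH
Reagents that add atoms: none
Why: Fluoride cleavage of the aryl silyl ether frees the one naphthol (the later ether oxygen) that is to direct the next C–C bond formation.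

Step 6
Reactants: 8 4,5,7-trimethoxynaphthalen-2-ol; 9 (E)-but-2-enal
Product: 10 (1R)-6,7,9-trimethoxy-1-methyl-2,3-dihydro-1H-benzo[f]chromen-3-ol (anomer mixture)
Conditions: (S)-2-[diphenyl(trimethylsilyloxy)methyl]pyrrolidine (20 mol %), PhCO2H (20 mol %), toluene, 0 °C
Reagents that add atoms: none
Why: Iminium-catalysed Friedel–Crafts alkylation of the 2-naphthol at C-1 (ortho to OH, para to 4-OMe) and hemiacetal closure; the silyloxydiphenylmethyl group of the (S)-catalyst shields one face of the (E)-iminium ion, so the naphthol should add to the open face and set the benzylic carbon (later C-5') as R.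

Step 7
Reactants: 10 (1R)-6,7,9-trimethoxy-1-methyl-2,3-dihydro-1H-benzo[f]chromen-3-ol
Product: 11 (1R)-6,7,9-trimethoxy-1-methyl-1,2-dihydro-3H-benzo[f]chromen-3-one
Conditions: (n-Pr4N)RuO4 (5 mol %), N-methylmorpholine N-oxide, 4 Å MS, CH2Cl2, 23 °C
Reagents that add atoms: none
Why: Ley–Griffith oxidation of a lactol to the lactone; the lactone ties up the ring A oxygen and activates the carbonyl carbon for the aryl ketone synthesis, and the stereocentre is not involved.

Step 8
Reactants: 11 (1R)-6,7,9-trimethoxy-1-methyl-1,2-dihydro-3H-benzo[f]chromen-3-one; 12 1,3-dimethoxybenzene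
Product: 15 (3R)-3-{2-[(tert-butyldimethylsilyl)oxy]-4,5,7-trimethoxynaphthalen-1-yl}-1-(2,6-dimethoxyphenyl)butan-1-one, via (2,6-dimethoxyphenyl)lithium 13 (not isolated), via lithium naphtholate 14 (not isolated)
Conditions: 12, n-BuLi, THF, 0 → 23 °C; 11, −78 → 0 °C; then TBSCl, DMF, 0 → 23 °C
Reagents that add atoms: tert-butyl(chloro)dimethylsilane (TBSCl), CC(C)(C)[Si](C)(C)Cl
Why: Directed ortho-lithiation between the two methoxy groups, acyl substitution at the aryl lactone (the naphtholate leaving group lets the adduct collapse to a 2,6-disubstituted aryl ketone too hindered for a second addition) and O-silylation of the lithium naphtholate; the stereocentre is not touched.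

Step 9
Reactants: 15 (3R)-3-{2-[(tert-butyldimethylsilyl)oxy]-4,5,7-trimethoxynaphthalen-1-yl}-1-(2,6-dimethoxyphenyl)butan-1-one; 16 tert-butyl (E)-but-2-enoate
Product: 17 tert-butyl (3S,4R,5R)-5-{2-[(tert-butyldimethylsilyl)oxy]-4,5,7-trimethoxynaphthalen-1-yl}-4-(2,6-dimethoxybenzoyl)-3-methylhexanoate
Conditions: LiN(i-Pr)2 (1.05 equiv), THF, −78 °C; 16, −78 → −40 °C; AcOH, −78 °C
Reagents that add atoms: none
Why: Michael addition of a ketone lithium enolate to an (E)-enoate: LiN(i-Pr)2 gives the Z(O)-enolate of the aryl ketone, 1,3-allylic strain holds the C-5' hydrogen in the enolate plane so that the enoate should approach anti to the silyloxynaphthyl group (C-4' R), and the chelated transition state of Z-enolates with the β-methyl group anti to the enolate carbon should give the anti adduct (C-3' S).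

Step 10
Reactants: 17 tert-butyl (3S,4R,5R)-5-{2-[(tert-butyldimethylsilyl)oxy]-4,5,7-trimethoxynaphthalen-1-yl}-4-(2,6-dimethoxybenzoyl)-3-methylhexanoate
Product: 18 (3S,4R,5R)-5-{2-[(tert-butyldimethylsilyl)oxy]-4,5,7-trimethoxynaphthalen-1-yl}-4-(2,6-dimethoxybenzoyl)-3-methylhexanoic acid
Conditions: CF3CO2H, CH2Cl2, anisole (cation scavenger), 0 → 23 °C
Reagents that add atoms: none
Why: Acidolysis of the tert-butyl ester (loss of isobutene); the aryl silyl ether, the hindered ketone and the stereocentres should survive, and anisole keeps the tert-butyl cation off the electron-rich naphthalene.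

Step 11
Reactants: 19 2-bromobenzene-1,3-diol
Product: 20 2-bromo-1,3-bis(trimethylsilyloxy)benzene
Conditions: hexamethyldisilazane, THF, reflux; evaporation
Reagents that add atoms: hexamethyldisilazane, C[Si](C)(C)N[Si](C)(C)C
Why: Silylation of both phenols with hexamethyldisilazane, the usual first stage of a 2-silylaryl triflate synthesis.

Step 12
Reactants: 20 2-bromo-1,3-bis(trimethylsilyloxy)benzene
Product: 23 3-hydroxy-2-(trimethylsilyl)phenyl trifluoromethanesulfonate, via lithium silylphenolate 21 (not isolated), via silyloxy triflate 22 (not isolated)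
Conditions: n-BuLi, THF, −78 °C; Tf2O, −78 → 0 °C; 1 M HCl work-up
Reagents that add atoms: trifluoromethanesulfonic anhydride, O=S(=O)(OS(=O)(=O)C(F)(F)F)C(F)(F)F
Why: Bromine–lithium exchange, 1,3 O→C silyl migration (retro-Brook) to the C-silyl lithium phenolate, O-triflation, and hydrolysis of the remaining labile aryl O–SiMe3 in the acidic work-up; a basic work-up is avoided because the phenolate of 23 would itself start aryne formation.

Step 13
Reactants: 18 (3S,4R,5R)-5-{2-[(tert-butyldimethylsilyl)oxy]-4,5,7-trimethoxynaphthalen-1-yl}-4-(2,6-dimethoxybenzoyl)-3-methylhexanoic acid; 23 3-hydroxy-2-(trimethylsilyl)phenyl trifluoromethanesulfonate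
Product: 24 3-{[(trifluoromethyl)sulfonyl]oxy}-2-(trimethylsilyl)phenyl (3S,4R,5R)-5-{2-[(tert-butyldimethylsilyl)oxy]-4,5,7-trimethoxynaphthalen-1-yl}-4-(2,6-dimethoxybenzoyl)-3-methylhexanoate
Conditions: N-(3-dimethylaminopropyl)-N′-ethylcarbodiimide hydrochloride, DMAP (cat.), CH2Cl2, 0 → 23 °C
Reagents that add atoms: none
Why: Steglich-type carbodiimide esterification of a phenol under near-neutral conditions that do not trigger the silyl triflate; the ring A oxygen is still silylated, so only the external phenol can be acylated.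

Step 14
Reactants: 24 3-{[(trifluoromethyl)sulfonyl]oxy}-2-(trimethylsilyl)phenyl (3S,4R,5R)-5-{2-[(tert-butyldimethylsilyl)oxy]-4,5,7-trimethoxynaphthalen-1-yl}-4-(2,6-dimethoxybenzoyl)-3-methylhexanoate
Product: 27 ten-membered ansa ketone (ring D: 2-acyl-3-hydroxy-1-naphthyloxy; C-3' S C-4' R C-5' R), via naphtholate aryne 25 (not isolated), via twelve-membered aryl anion 26 (not isolated)
Conditions: Bu4N[Ph3SiF2] (3 equiv), THF, 40 °C, 24 added by syringe pump to a final 1 mM; AcOH
Reagents that add atoms: none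
Why: Proposed new method: fluoride cleaves the naphthyl silyl ether to the naphtholate and, by attack at SiMe3 with loss of triflate, unmasks a 3-acyloxybenzyne; the naphtholate oxygen adds to the aryne carbon distal to the acyloxy group (twelve-membered ring, 12-endo-dig nucleophilic addition), and the aryl anion formed between the two oxygens attacks the ester carbonyl through a four-membered transition state (4-exo-trig addition–fragmentation) and expels the ring D phenoxide, a 1,3 O→C acyl shift that contracts the ring from twelve to ten atoms. The closest known reaction types are the fluoride-induced O-arylation of phenols with arynes from 2-silylaryl triflates and the insertion of arynes into the C–O bond of carboxylic acids, where an ortho-acyloxyaryl anion gives an ortho-hydroxyaryl ketone (anionic Fries-type shift); ring contraction of aryl macrolactones to ansa ketones is known in the photo-Fries variant. The regioselectivity (oxygen at the distal carbon, acyl at the carbon between the two oxygens) follows from the inductive effect of the acyloxy group on the distorted aryne, so no blocking or directing group has to be removed afterwards. The intramolecular course is secured by slow addition at high dilution in the absence of any other good nucleophile, and the acyl shift should outrun protonation of the aryl anion because of the four-membered geometry and the aprotic solvent. No stereocentre is formed, and the three existing ones carry no proton acidic enough to be removed by the naphtholate or fluoride.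

Step 15
Reactants: 27 ten-membered ansa ketone
Product: 29 CNP0225737.1 (target), via hexaphenol ketone 28 (not isolated)
Conditions: BBr3 (12 equiv), CH2Cl2, −78 → 0 °C, argon; then MeOH, 40 °C
Reagents that add atoms: none
Why: Lewis-acid cleavage of the five aryl methyl ethers, then acid-catalysed intramolecular Friedel–Crafts hydroxyalkylation of the ring E ketone at C-8 of the naphthalene (ortho and para to the two freed ring B hydroxyls, the only peri position in reach) and loss of water should give ring C and the para-quinone methide, the presumed biosynthetic closure; no stereocentre is formed and enolisation at C-4' is disfavoured by the 2,6-disubstituted aryl ketone.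

**Compound list**

1 | 3,5-dimethoxyphenylacetic acid | COc1cc(CC(=O)O)cc(OC)c1 | starting material
2 | ethyl potassium malonate | CCOC(=O)CC(=O)[O-].[K+] | starting material
3 | 2-(3,5-dimethoxyphenyl)-1-(1H-imidazol-1-yl)ethan-1-one | COc1cc(CC(=O)n2ccnc2)cc(OC)c1 | intermediate
4 | ethyl 4-(3,5-dimethoxyphenyl)-3-oxobutanoate | CCOC(=O)CC(=O)Cc1cc(OC)cc(OC)c1 | intermediate
5 | 6,8-dimethoxynaphthalene-1,3-diol | Oc1cc(O)cc2cc(OC)cc(OC)c12 | intermediate
6 | 6,8-dimethoxy-3-[(triisopropylsilyl)oxy]naphthalen-1-ol | Oc1cc(O[Si](C(C)C)(C(C)C)C(C)C)cc2cc(OC)cc(OC)c12 | intermediate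
7 | triisopropyl[(4,5,7-trimethoxynaphthalen-2-yl)oxy]silane | COc1cc(O[Si](C(C)C)(C(C)C)C(C)C)cc2cc(OC)cc(OC)c12 | intermediate
8 | 4,5,7-trimethoxynaphthalen-2-ol | COc1cc(O)cc2cc(OC)cc(OC)c12 | intermediate
9 | (E)-but-2-enal | C/C=C/C=O | starting material
10 | (1R)-6,7,9-trimethoxy-1-methyl-2,3-dihydro-1H-benzo[f]chromen-3-ol | OC1C[C@@H](C)c2c(O1)cc(OC)c1c(OC)cc(OC)cc21 | intermediate
11 | (1R)-6,7,9-trimethoxy-1-methyl-1,2-dihydro-3H-benzo[f]chromen-3-one | O=C1C[C@@H](C)c2c(O1)cc(OC)c1c(OC)cc(OC)cc21 | intermediate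
12 | 1,3-dimethoxybenzene | COc1cccc(OC)c1 | starting material
13 | (2,6-dimethoxyphenyl)lithium | [Li]c1c(OC)cccc1OC | intermediate
14 | lithium 1-[(2R)-4-(2,6-dimethoxyphenyl)-4-oxobutan-2-yl]-4,5,7-trimethoxynaphthalen-2-olate | [Li+].COc1cccc(OC)c1C(=O)C[C@@H](C)c1c([O-])cc(OC)c2c(OC)cc(OC)cc12 | intermediate
15 | (3R)-3-{2-[(tert-butyldimethylsilyl)oxy]-4,5,7-trimethoxynaphthalen-1-yl}-1-(2,6-dimethoxyphenyl)butan-1-one | COc1cccc(OC)c1C(=O)C[C@@H](C)c1c(O[Si](C)(C)C(C)(C)C)cc(OC)c2c(OC)cc(OC)cc12 | intermediate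
16 | tert-butyl (E)-but-2-enoate | C/C=C/C(=O)OC(C)(C)C | starting material
17 | tert-butyl (3S,4R,5R)-5-{2-[(tert-butyldimethylsilyl)oxy]-4,5,7-trimethoxynaphthalen-1-yl}-4-(2,6-dimethoxybenzoyl)-3-methylhexanoate | CC(C)(C)OC(=O)C[C@H](C)[C@@H](C(=O)c1c(OC)cccc1OC)[C@@H](C)c1c(O[Si](C)(C)C(C)(C)C)cc(OC)c2c(OC)cc(OC)cc12 | intermediate
18 | (3S,4R,5R)-5-{2-[(tert-butyldimethylsilyl)oxy]-4,5,7-trimethoxynaphthalen-1-yl}-4-(2,6-dimethoxybenzoyl)-3-methylhexanoic acid | OC(=O)C[C@H](C)[C@@H](C(=O)c1c(OC)cccc1OC)[C@@H](C)c1c(O[Si](C)(C)C(C)(C)C)cc(OC)c2c(OC)cc(OC)cc12 | intermediate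
19 | 2-bromobenzene-1,3-diol | Oc1cccc(O)c1Br | starting material
20 | 2-bromo-1,3-bis(trimethylsilyloxy)benzene | C[Si](C)(C)Oc1cccc(O[Si](C)(C)C)c1Br | intermediate
21 | lithium 2-(trimethylsilyl)-3-(trimethylsilyloxy)phenolate | [Li+].[O-]c1cccc(O[Si](C)(C)C)c1[Si](C)(C)C | intermediate
22 | 2-(trimethylsilyl)-3-(trimethylsilyloxy)phenyl trifluoromethanesulfonate | C[Si](C)(C)Oc1cccc(OS(=O)(=O)C(F)(F)F)c1[Si](C)(C)C | intermediate
23 | 3-hydroxy-2-(trimethylsilyl)phenyl trifluoromethanesulfonate | Oc1cccc(OS(=O)(=O)C(F)(F)F)c1[Si](C)(C)C | intermediate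
24 | 3-{[(trifluoromethyl)sulfonyl]oxy}-2-(trimethylsilyl)phenyl ester of acid 18 | O=C(Oc1cccc(OS(=O)(=O)C(F)(F)F)c1[Si](C)(C)C)C[C@H](C)[C@@H](C(=O)c1c(OC)cccc1OC)[C@@H](C)c1c(O[Si](C)(C)C(C)(C)C)cc(OC)c2c(OC)cc(OC)cc12 | intermediate
25 | tetrabutylammonium naphtholate bearing the 3-acyloxybenzyne (2,3-didehydrophenyl ester) | O=C(OC1=CC=CC#C1)C[C@H](C)[C@@H](C(=O)c1c(OC)cccc1OC)[C@@H](C)c1c([O-])cc(OC)c2c(OC)cc(OC)cc12.CCCC[N+](CCCC)(CCCC)CCCC | intermediate
26 | tetrabutylammonium salt of the twelve-membered aryl ester carbanion (anion at ring D C-2 between ester O and ether O) | O=C1C[C@H](C)[C@@H](C(=O)c2c(OC)cccc2OC)[C@@H](C)c2c3cc(OC)cc(OC)c3c(OC)cc2Oc2cccc(O1)[c-]2.CCCC[N+](CCCC)(CCCC)CCCC | intermediate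
27 | ten-membered ansa ketone: ring D 2-acyl-3-hydroxy-1-(naphthyloxy); chain C-3' (S)-methyl, C-4' (R)-2,6-dimethoxybenzoyl, C-5' (R)-methyl; naphthalene 4,5,7-trimethoxy | C[C@H]1CC(=O)c2c(O)cccc2Oc2cc(OC)c3c(OC)cc(OC)cc3c2[C@H](C)[C@@H]1C(=O)c1c(OC)cccc1OC | intermediate
28 | hexaphenol of 27 (all five methyl ethers cleaved, ring E ketone still open) | C[C@H]1CC(=O)c2c(O)cccc2Oc2cc(O)c3c(O)cc(O)cc3c2[C@H](C)[C@@H]1C(=O)c1c(O)cccc1O | intermediate
29 | CNP0225737.1 | C[C@H]1CC(=O)c2c(O)cccc2Oc2cc(O)c3c4c2[C@H](C)[C@@H]1C(c1c(O)cccc1O)=C4C(O)=CC3=O | target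

**Count and risks**

Total steps: 15. Longest linear sequence: 13 (steps 1–10, 13, 14, 15).

Steps most likely to fail:

1. Step 14 (Proposed new method). The aryne may form before the naphtholate is unveiled, or be captured between molecules or by fluoride; the aryl ester may also pass its acyl group to the naphtholate before the aryne forms. The fallback uses known chemistry; it sets out from 17 and comes back at 27. Bu4NF/AcOH removes the silyl group of 17 to give tert-butyl (3S,4R,5R)-4-(2,6-dimethoxybenzoyl)-5-(2-hydroxy-4,5,7-trimethoxynaphthalen-1-yl)-3-methylhexanoate F1. Chan–Lam coupling with [3-(benzyloxy)phenyl]boronic acid (Cu(OAc)2, pyridine, 4 Å MS, air, CH2Cl2, 23 °C) should give the 3-(benzyloxy)phenyl naphthyl ether F2. Hydrogenolysis (H2, Pd/C, EtOAc) should give the phenol F3, and CF3CO2H the hydroxy acid F4. Yamaguchi macrolactonisation (2,4,6-trichlorobenzoyl chloride, Et3N; DMAP, toluene, high dilution) should give the isolated twelve-membered aryl lactone F5. Irradiation at 254 nm (photo-Fries rearrangement, the known ring contraction of aryl macrolactones) should move the acyl group to the ring D carbon between the two oxygens and give 27, to be separated from the isomer acylated at the other ortho position.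

2. Step 9. The hindered enolate may react slowly with the enoate, facial selectivity at the enolate may be poor, or the adduct enolate may equilibrate. The fallback sets out from 11 and comes back at 18. Lithium (E)-but-2-en-1-olate opens lactone 11 and TBSCl silylates the naphtholate to give the crotyl ester (2E)-but-2-en-1-yl (3R)-3-{2-[(tert-butyldimethylsilyl)oxy]-4,5,7-trimethoxynaphthalen-1-yl}butanoate F6. Ireland–Claisen rearrangement (LiN(i-Pr)2, THF, −78 °C; Me3SiCl; → 23 °C) through the E(O)-enolate and a chair transition state should give the anti acid (2R,3S)-2-[(1R)-1-{2-[(tert-butyldimethylsilyl)oxy]-4,5,7-trimethoxynaphthalen-1-yl}ethyl]-3-methylpent-4-enoic acid F7. Here the C–C bond forms within the molecule and the topicity is fixed by the ring-shaped transition state. (2,6-Dimethoxyphenyl)lithium (2.2 equiv) should convert the acid into the aryl ketone F8. 9-Borabicyclo[3.3.1]nonane then NaBO3 should give the primary alcohol F9, Dess–Martin periodinane the aldehyde F10, and NaClO2 (NaH2PO4, 2-methylbut-2-ene) the acid 18.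

3. Step 15. The electron-rich naphthalenetriol set free before ring C closes may be oxidised by air, ether cleavage may be incomplete, or acid may epimerise C-4'. The fallback sets out from 27 and comes back at 29, closing ring C before the phenols are freed. CF3SO3H in CH2Cl2 at 0 °C should effect the Friedel–Crafts cyclodehydration of the ring E ketone onto the still methylated ring B; hydrolysis of the methoxy-stabilised cation in the aqueous work-up releases methanol and should give the robust tetra-O-methyl quinone methide F11. BBr3 (CH2Cl2, −78 → 0 °C) then cleaves the four remaining methyl ethers to give 29.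

Further compounds
F1 | step 14 | tert-butyl (3S,4R,5R)-4-(2,6-dimethoxybenzoyl)-5-(2-hydroxy-4,5,7-trimethoxynaphthalen-1-yl)-3-methylhexanoate | CC(C)(C)OC(=O)C[C@H](C)[C@@H](C(=O)c1c(OC)cccc1OC)[C@@H](C)c1c(O)cc(OC)c2c(OC)cc(OC)cc12
F2 | step 14 | tert-butyl (3S,4R,5R)-5-{2-[3-(benzyloxy)phenoxy]-4,5,7-trimethoxynaphthalen-1-yl}-4-(2,6-dimethoxybenzoyl)-3-methylhexanoate | CC(C)(C)OC(=O)C[C@H](C)[C@@H](C(=O)c1c(OC)cccc1OC)[C@@H](C)c1c(Oc3cccc(OCc4ccccc4)c3)cc(OC)c2c(OC)cc(OC)cc12
F3 | step 14 | tert-butyl (3S,4R,5R)-4-(2,6-dimethoxybenzoyl)-5-[2-(3-hydroxyphenoxy)-4,5,7-trimethoxynaphthalen-1-yl]-3-methylhexanoate | CC(C)(C)OC(=O)C[C@H](C)[C@@H](C(=O)c1c(OC)cccc1OC)[C@@H](C)c1c(Oc3cccc(O)c3)cc(OC)c2c(OC)cc(OC)cc12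
F4 | step 14 | (3S,4R,5R)-4-(2,6-dimethoxybenzoyl)-5-[2-(3-hydroxyphenoxy)-4,5,7-trimethoxynaphthalen-1-yl]-3-methylhexanoic acid | OC(=O)C[C@H](C)[C@@H](C(=O)c1c(OC)cccc1OC)[C@@H](C)c1c(Oc3cccc(O)c3)cc(OC)c2c(OC)cc(OC)cc12
F5 | step 14 | twelve-membered aryl lactone of F4 (ester between the chain carboxyl and the 3-hydroxyphenoxy OH) | O=C1C[C@H](C)[C@@H](C(=O)c2c(OC)cccc2OC)[C@@H](C)c2c3cc(OC)cc(OC)c3c(OC)cc2Oc2cccc(O1)c2
F6 | step 9 | (2E)-but-2-en-1-yl (3R)-3-{2-[(tert-butyldimethylsilyl)oxy]-4,5,7-trimethoxynaphthalen-1-yl}butanoate | C/C=C/COC(=O)C[C@@H](C)c1c(O[Si](C)(C)C(C)(C)C)cc(OC)c2c(OC)cc(OC)cc12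
F7 | step 9 | (2R,3S)-2-[(1R)-1-{2-[(tert-butyldimethylsilyl)oxy]-4,5,7-trimethoxynaphthalen-1-yl}ethyl]-3-methylpent-4-enoic acid | C=C[C@H](C)[C@@H](C(=O)O)[C@@H](C)c1c(O[Si](C)(C)C(C)(C)C)cc(OC)c2c(OC)cc(OC)cc12
F8 | step 9 | (2R,3S)-2-[(1R)-1-{2-[(tert-butyldimethylsilyl)oxy]-4,5,7-trimethoxynaphthalen-1-yl}ethyl]-1-(2,6-dimethoxyphenyl)-3-methylpent-4-en-1-one | C=C[C@H](C)[C@@H](C(=O)c1c(OC)cccc1OC)[C@@H](C)c1c(O[Si](C)(C)C(C)(C)C)cc(OC)c2c(OC)cc(OC)cc12
F9 | step 9 | (2R,3S)-2-[(1R)-1-{2-[(tert-butyldimethylsilyl)oxy]-4,5,7-trimethoxynaphthalen-1-yl}ethyl]-1-(2,6-dimethoxyphenyl)-5-hydroxy-3-methylpentan-1-one | OCC[C@H](C)[C@@H](C(=O)c1c(OC)cccc1OC)[C@@H](C)c1c(O[Si](C)(C)C(C)(C)C)cc(OC)c2c(OC)cc(OC)cc12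
F10 | step 9 | (3S,4R,5R)-5-{2-[(tert-butyldimethylsilyl)oxy]-4,5,7-trimethoxynaphthalen-1-yl}-4-(2,6-dimethoxybenzoyl)-3-methylhexanal | O=CC[C@H](C)[C@@H](C(=O)c1c(OC)cccc1OC)[C@@H](C)c1c(O[Si](C)(C)C(C)(C)C)cc(OC)c2c(OC)cc(OC)cc12
F11 | step 15 | tetra-O-methyl ether of the target (methyl on the ring A hydroxyl, on the ring B enol oxygen and on both ring E oxygens; ring D hydroxyl free) | C[C@H]1CC(=O)c2c(O)cccc2Oc2cc(OC)c3c4c2[C@H](C)[C@@H]1C(c1c(OC)cccc1OC)=C4C(OC)=CC3=O
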